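All runs were computed on assumed constants; noise was put on by code.

If you follow one molecule of substrate through these flasks, ask one thing: what is its chance of ending as target?

common to all: gas 0.53 mM (held)
- birch: substrate 6.1 mM; run made earlier
- larch: substrate 17 mM; run made earlier
- maple: substrate 35 mM; run made earlier
- violet: substrate 5.0 mM; time 20 min
- teal: substrate 15 mM; time 20 min
- blue: substrate 50 mM; time 20 min

| birch: time / min | birch: target / % | larch: time / min | larch: target / % | maple: time / min | maple: target / % |
|---|---|---|---|---|---|
| 3.00 | 16.0 | 1.33 | 4.9 | 1.00 | 0.3 |
| 6.00 | 25.2 | 4.00 | 18.5 | 2.00 | 7.4 |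
| 8.00 | 29.1 | 6.00 | 25.8 | 4.00 | 16.1 |
| 12.0 | 33.8 | 10.0 | 32.9 | 8.00 | 31.8 |
| 15.0 | 36.0 | 15.0 | 35.3 | 15.0 | 35.3 |

(scatter of a reading: 1 percentage point)

- what was read earlier has a scatter of 1 percentage point, one standard deviation
- at the start none of the gas is in solution
- "hardly changes" means that all values lie within two and a half points (for a concentration: within two and a half percent of the largest)

- [target] at the end for violet, teal, blue, in this order
- the course of these numbers from the first flask to the last (falls all the way / falls, then rises / hardly changes / rises, then falls / rises all the way)

The last readings of birch, larch and maple, at 15.0 min, are 36.0%, 35.3% and 35.3% of the charge. Their mean, 35.5%, is your target share, the fraction of the charge read as target at that time. From birch to maple the charge grows 5.74 times, yet these readings differ by 0.7 percentage points, with a scatter of 1 point. My own reckoning takes the same share for 20 min, multiplies it by each charge and gives 1.78 mM, 5.33 mM and 17.8 mM.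

Now turn the question round. For the row to break at its last step, blue must end below teal. With teal at the target share, blue's share at 20 min must then stay under 10.7%. That means an average climb under 0.00533 min⁻¹ of blue's charge. Maple's readings climbed 0.0407 min⁻¹ of its own charge between 2.00 min and 8.00 min. Suppose the gas held the amount made per minute at maple's level. Blue would still climb 0.0285 min⁻¹ of its charge, faster by a factor of 5.35. It would reach the target share in 12.5 min, sooner than 20 min. So watch blue's climb.

The forecast gives 1.85 mM, 5.5 mM and 18 mM, rises all the way, its last value above mine, and holds that “selectivity seems independent of concentration”.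

The flasks give 1.82 mM, 5.53 mM and 19.1 mM; the course rises all the way.

    reagent + intermediate A → intermediate B (k = 167 M⁻¹ s⁻¹)
    reagent + intermediate A → side product A (k = 17.0 M⁻¹ s⁻¹)
    reagent + intermediate B ⇌ intermediate C (K = 92000 M⁻¹, k = 9.18 M⁻¹ s⁻¹)
    gas ⇌ reagent, rate k4*(csat - [reagent]) (kL = 0.503 s⁻¹)
    intermediate B → target (k = 0.0115 s⁻¹)
    intermediate B → side product B (k = 0.0123 s⁻¹)
    substrate → intermediate A (k = 0.00352 s⁻¹)

Substrate, the limiting reagent, stands at 1.46% of the charge in violet at the end and at 1.46% in blue. On teal, the target share gives 5.33 mM, and teal holds 5.53 mM. On blue it gives 17.8 mM, and blue holds 19.1 mM, which is 38.2% of its charge at 20.0 min.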